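(The runs come from a simulation from invented constants; scatter was added.)

26.8 fills of the dissolved gas: that is what Monday's flask turned into target by 40.0 min, so gas must keep crossing from the gas phase while the starting material reacts. The question is whether the crossing keeps up as the charge grows.

| setting | Wednesday's | Monday's | violet | red | teal |
|---|---|---|---|---|---|
| starting material | 0.026 M (in portions, 4) | 0.24 M (in portions, 4) | 0.030 M (in portions, 4) | 0.10 M (in portions, 4) | 0.30 M (in portions, 4) |
| gas phase | 4.3 mM (held) | 4.3 mM (held) | 4.3 mM (held) | 4.3 mM (held) | 4.3 mM (held) |
| remark | run made earlier; portions every 1.0 min | run made earlier; portions every 1.0 min | the portions of starting material follow each other after 1.0 min, the first at the start | the portions of starting material follow each other after 1.0 min, the first at the start | the portions of starting material follow each other after 1.0 min, the first at the start |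
| time |  |  | 40 min | 40 min | 40 min |

- Wednesday's (time / min: target / %, starting material / %): 3.00: 2, 70; 8.00: 14, 74; 15.0: 24, 59; 40.0: 46, 19
- Monday's (time / min: target / %, starting material / %): 3.00: 4, 67; 8.00: 16, 78; 15.0: 24, 59; 40.0: 48, 22

(readings scatter by 1.5 percentage points)

- amount of target at the end, in percent of the starting material charged for violet, red, teal, in this order
- how the row runs (hardly changes / falls all the way / falls, then rises / rises, then falls / rises all the way)

- at the start none of the gas is dissolved
- the numbers in the tables scatter with a standard deviation of 1.5 percentage points
- steps under discussion: gas phase <-> dissolved gas; starting material -> side product; starting material + dissolved gas -> target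
- "hardly changes" means that all values lie within two and a half points (for a concentration: within two and a half percent of the largest)

I carry one quantity, the shortfall per molar, a: the fraction by which dissolved gas lies below saturation, per mole per litre of charge. I take the shortfall to grow in proportion to the charge, and I assume that the end target falls short by the same fraction.

From above, with no shortfall, the percentage ignores the charge, and the two runs average 47.0 % at the end. From below, a crude floor comes from supposing Monday's crossing was already at its ceiling: teal then makes Monday's moles of target, which is 38.4 % of its charge.

The readings tighten that floor. Monday ends above Wednesday, but a difference of two readings could hide 4.88 % of relative loss at two standard deviations. Spread over the 0.214 M between the charges, this gives a at most 0.228 M⁻¹. On that assumption, teal's shortfall is at most 6.83 % and its floor is 43.8 %. While gas stays near saturation, the target step is pseudo-first-order in starting material.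

The forecast gives 47 %, 47 %, 47 %, so hardly changes, on the ground that “Matching percentages mean both routes are effectively first order in starting material”. For teal it stands inside my bracket, at the top edge. My bracket is 3.2 percentage points wide, so I expect the same shape but cannot prove it from these readings.

The flasks give 47.0 %, 46.7 %, 45.9 %: hardly changes.

    gas phase ⇌ dissolved gas, rate k1*(csat - [dissolved gas]) (kL = 24.0 min⁻¹)
    starting material → side product (k = 0.0170 min⁻¹)
    starting material + dissolved gas → target (k = 5.70 M⁻¹ min⁻¹)

In teal at 20.0 min, with 47.4 % of the charge left, gas crosses with a constant of 24 min⁻¹, while the target step uses it at 0.811 min⁻¹. Their ratio puts the shortfall near 3.38 % at that moment, under the ceiling of 6.83 % that a set for teal. On red, a allows at most 2.28 %, a floor of 45.9 %, and red ends at 46.7 %.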